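## The problem

Target 20 is 7-hydroxy-5-methoxy-3-(4-methoxybenzyl)-6-methyl-4-oxo-4H-chromene-8-carbaldehyde. It is a 3-benzylchromone: the pyranone ring C is fused to a benzo ring A that carries no hydrogen (OMe at C5, CH3 at C6, OH at C7, CHO at C8), and ring B (4-methoxyphenyl) hangs from C3 through one methylene. There is no stereocentre, so nothing has to be set or relayed; the only stereochemical element on the way is the geometry of one enol ether double bond, which decides whether two chain ends can meet. The real difficulty is regiochemical. Ring A is a C-methylphloroglucinol whose three oxygens end as three different functions (methyl ether at C5, free phenol at C7, ring oxygen O1 on C8a), and alkylation or acylation of a preformed methylphloroglucinol does not tell these positions apart reliably. Three groups need care: the ortho-hydroxy aldehyde at C7/C8 (condensation, oxidation), the pyranone ring (opened at C2 by hydroxide, alkoxide or amines), and the C5 methyl ether peri to the C4 carbonyl (removed by strong Lewis acids such as BCl3). This fixes the order: strongly basic chemistry before ring C exists, and the aldehyde last. The feature that opens the synthesis is that ring A is an acylphloroglucinol, with oxygen on C5, C7 and C8a and the acyl carbon C4 on C4a. The chain C4–C4a–C5–C6–C7–C8–C8a is therefore a folded tetraketide, whose C8a can be an ester carbon and whose C5 oxygen can travel as a methyl enol ether.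

## Retrosynthesis

**20 to 18.** The C8–CHO bond is cut first. In 18 the position C8 is the only unsubstituted carbon of ring A and lies ortho to the free C7 phenol, so a phenol-directed formylation has no regiochemical choice. Carrying the formyl carbon through the earlier steps would expose an aldehyde to carbanions and to an iminium reagent. The precursor 18 lacks only the most sensitive group. The forward step must formylate ring A without touching ring B or opening ring C.

**18 to 16.** Ring C is opened at O1–C2 and C2–C3, which takes C2 out as a one-carbon electrophile. The neighbouring cut at the C3–CH2 bond (condensation of a chromanone with an aromatic aldehyde, then double-bond migration) would need a chromanone and two extra steps. The dihydrochalcone 16 already holds the benzyl carbons as its propanoyl chain, and only its C8a hydroxyl is ortho to the ketone, so ring closure can go one way only. 16 has one ring less and no heterocycle. The forward step has to formylate the α-methylene and close onto C8a–OH in the presence of a free C7 phenol and a free C8–H.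

**16 to 14 (key).** Ring A is opened at C4a–C8a, the bond a Claisen condensation makes. Cutting C4–C4a on the arene instead (acylation of a preformed ring A) would bring back the problem of telling the three oxygens apart. In the open chain 14 each oxygen is already in its final state: C5 as a methyl enol ether, C7 as a ketone, C8a as a methyl ester, with the C6 methyl in place. 14 is acyclic apart from ring B and has no stereocentre. The forward reaction must fold in the Claisen mode (C4a onto the C8a ester) and not in the aldol mode (C8 onto the C4 ketone).

**14 to 9 and 12.** The C4–C4a bond is cut at the open-chain stage, where it is the acylation of a terminal carbanion. This divides 14 into the C8a–C4a piece 9 and the ring B piece 12. Making the C7–C8 bond last would mean homologating an ester next to a free ketone. The forward step asks for a dianion of 9 that reacts at its terminal carbon C4a only, and for an acyl donor that stops at the ketone; the Weinreb amide 12 meets the second demand.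

**9 to 4 and 5.** The C7–C8 bond is cut, so that C8 and C8a come from Meldrum's acid 5 through the acyl derivative 7. A crossed Claisen condensation on ester 3 would fail, because 3 is a vinylogous carbonate with an acidic γ-methyl. Acid 4 is a six-carbon compound. The forward steps must activate a deactivated acid and cleave the dioxanedione without losing the enol ether.

**4 to 3 to 1, and 12 to 10.** The enol ether of 4 comes from ester 3, which is the O-methylation product of the single ketone of commercial 1. The C5–OMe group is therefore fixed at the very start, with no selectivity question, and the E geometry needed later is the usual one for such β-methoxy enoates. Amide 12 is one step from the commercial acid 10.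

## Roads not taken

**Alternative 1:** The cut goes through C4a–C5 and C8–C8a, so ring A is annulated onto a finished pyranone. Forward, the sulfinyl-activated pyranone A2 (3-(4-methoxybenzyl)-5-(4-tolylsulfinyl)-4H-pyran-4-one) acts as dienophile toward the ketene-acetal diene A3 (1,1-dimethoxy-2-methyl-3-(trimethylsilyloxy)buta-1,3-diene). The adduct aromatises by loss of the sulfinyl group and of one methoxy group, and mild acid frees the C7 phenol to give A1, which is the same compound as 18.
- Merits: the polarity of the partners sets the regiochemistry (the nucleophilic CH2 end of A3 bonds to C8a, β to the carbonyl). The C5–OMe/C6–Me/C7–OH pattern arrives in one convergent step, and ring C with its benzyl group is already present. In convergence and in reaching 18 directly this road is better: it would spare step 8 and has no Claisen-versus-aldol question.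
- Weak points: A2 is a 3,5-disubstituted 4-pyranone with free C2 and C6 and needs its own multi-step preparation, including sulfenylation and oxidation. 4-Pyranones are reluctant dienophiles even when activated. A3 is a fully substituted, hydrolytically fragile ketene acetal. The formylation still follows.
- Comparison: the chosen plan sets against it three cheap commercial pieces (1, 5, 10), robust intermediates and an intramolecular ring closure driven by aromatisation. Once the syntheses of A2 and A3 are counted, it is very probably shorter overall.

**Alternative 2:** The cut is at C2–C3 and C3–C4, with C3 entering as a carbene carbon. Forward, a dihalocarbene cyclopropanates the C2=C3 bond of the siloxybenzofuran A5 (tert-butyl{[4-methoxy-6-(methoxymethoxy)-5-methyl-1-benzofuran-3-yl]oxy}dimethylsilane). The halocyclopropane opens with loss of halide and the silyl group to the 3-bromochromone A4 (3-bromo-5-methoxy-7-(methoxymethoxy)-6-methyl-4H-chromen-4-one). A benzylic cross-coupling at C3, acetal removal and formylation would follow.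
- Merits: the ring expansion is short and mild, and ring B is attached late, so a series of analogues varied in the benzyl group would be easier than in the chosen plan, where ring B enters four steps from the end.
- Weak points: A5 presupposes a benzofuranone whose ring A already carries the three differentiated oxygens and the methyl group, so the central problem is moved into the starting material unsolved. The electron-rich C7–H of A5 can compete for the electrophilic carbene. Three further steps separate A4 from the target.
- Comparison: the chosen plan builds the differentiated ring A from acyclic material; alternative 2 is superior only in late-stage modularity.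

**Alternative 3:** The cut is the C3–C4 bond. Forward, the aldehyde A7 (2-methoxy-6-{[3-(4-methoxyphenyl)prop-2-yn-1-yl]oxy}-3-methyl-4-(triisopropylsilyloxy)benzaldehyde) is treated with a thiazolium-derived carbene and a mild base. The Breslow intermediate adds across the tethered alkyne (6-exo-dig) to give A6, (E)-5-methoxy-3-(4-methoxybenzylidene)-6-methyl-7-(triisopropylsiloxy)chroman-4-one. Migration of the exocyclic double bond into the ring, desilylation and formylation would follow.
- Merits: ring C closes catalytically, with full atom economy and without strong acid, which is milder than step 8 of the chosen plan and in that respect better. A6 also belongs to the natural 3-benzylidenechromanone family, which the chosen plan does not reach.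
- Weak points: A7 needs three phenolic oxygens of a C-methylated benzaldehyde differentiated by hand (methyl, silyl, propargyl), which is again the unsolved regiochemical problem. Its aldehyde is electron-rich and flanked by two ortho oxygens, so formation of the Breslow intermediate should be slow. An unactivated internal aryl alkyne is at the edge of what intramolecular hydroacylation accepts. Two extra steps follow A6.
- Comparison: the chosen plan sets against it a ring A whose substitution pattern is fixed by the chain from which it is folded, and commodity starting materials.

Key step: step 7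

Remark: 1 is used as the racemate (its stereocentre disappears in step 1); LiN(iPr)2 and Mg(OMe)2 are taken as commercial solutions; atom labels C2 to C8a follow the chromone numbering of 20 throughout, also for open-chain compounds.

## Route

Step 1
Reactants: 1 methyl 2-methyl-3-oxobutanoate (methyl 2-methylacetoacetate)
Product: 3 methyl (2E)-3-methoxy-2-methylbut-2-enoate, via dimethyl ketal 2 (not isolated)
Conditions: HC(OMe)3, MeOH, cat. H2SO4, rt; then cat. p-TsOH, 120 °C, MeOH distilled off
Reagents that add atoms: trimethyl orthoformate, COC(OC)OC
Why: Acid-catalysed ketalisation with an orthoester and elimination of methanol to the conjugated β-methoxy enoate; the E isomer (ester trans to OMe) should predominate as for the parent β-methoxycrotonate, and it is the one that puts the future C4a methyl cis to the carbonyl.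

Step 2
Reactants: 3 methyl (2E)-3-methoxy-2-methylbut-2-enoate
Product: 4 (2E)-3-methoxy-2-methylbut-2-enoic acid
Conditions: KOH, MeOH/H2O, reflux; then 1 M HCl to pH 3, 0 °C
Reagents that add atoms: potassium hydroxide, [K+].[OH-]
Why: Saponification of a vinylogous carbonate ester; the enol ether is inert to base, and a brief cold acidification to pH 3 should protonate only the carboxylate.

Step 3
Reactants: 4 (2E)-3-methoxy-2-methylbut-2-enoic acid; 5 Meldrum's acid (2,2-dimethyl-1,3-dioxane-4,6-dione)
Product: 7 5-[(2E)-1-hydroxy-3-methoxy-2-methylbut-2-en-1-ylidene]-2,2-dimethyl-1,3-dioxane-4,6-dione, via acid chloride 6 (not isolated)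
Conditions: (COCl)2, cat. DMF, CH2Cl2, 0 °C to rt; then 5, pyridine, cat. DMAP, CH2Cl2, 0 °C to rt
Reagents that add atoms: none
Why: C-acylation of Meldrum's acid by an acid chloride in the presence of pyridine (Oikawa–Yonemitsu procedure); 6 is a vinylogous chloroformate of the known, isolable β-alkoxyacryloyl chloride type, and the base keeps HCl away from the enol ether.

Step 4
Reactants: 7 5-[(2E)-1-hydroxy-3-methoxy-2-methylbut-2-en-1-ylidene]-2,2-dimethyl-1,3-dioxane-4,6-dione
Product: 9 methyl (4E)-5-methoxy-4-methyl-3-oxohex-4-enoate, via acylketene 8 (not isolated)
Conditions: MeOH, toluene, reflux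
Reagents that add atoms: methanol, CO
Why: Thermal alcoholysis of an acyl Meldrum's acid: loss of acetone and CO2 gives the acylketene 8, which methanol traps as the β-keto ester; the neutral conditions leave the enol ether alone, and exchange with methanol would be degenerate.

Step 5
Reactants: 10 3-(4-methoxyphenyl)propanoic acid
Product: 12 N-methoxy-3-(4-methoxyphenyl)-N-methylpropanamide, via acyl imidazole 11 (not isolated)
Conditions: CDI, CH2Cl2, rt; then MeNHOMe·HCl, rt
Reagents that add atoms: N,O-dimethylhydroxylamine hydrochloride, CNOC.Cl
Why: Weinreb amide formation through the acyl imidazole (CDI activation) of an unhindered acid; the imidazole set free neutralises the amine hydrochloride.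

Step 6
Reactants: 9 methyl (4E)-5-methoxy-4-methyl-3-oxohex-4-enoate; 12 N-methoxy-3-(4-methoxyphenyl)-N-methylpropanamide
Product: 14 methyl (4E)-5-methoxy-9-(4-methoxyphenyl)-4-methyl-3,7-dioxonon-4-enoate, via dilithium dianion 13 (not isolated)
Conditions: LiN(iPr)2 (2.2 equiv), THF, −78 to −20 °C; then 12, −78 to −10 °C; aq NH4Cl, −20 °C
Reagents that add atoms: none
Why: Vinylogous Huckin–Weiler dianion acylation: after the β-keto ester is enolised, the only remaining acidic carbon conjugated to a carbonyl is the C4a methyl (γ to the C7 ketone through the enol ether and cis to it), and the resulting linear bis-enolate 13 should react at this terminal, least stabilised carbon. The N-methoxy-N-methyl amide holds the addition at the ketone level until the quench, so the more acidic product cannot consume dianion or be acylated again; any Z enol ether formed here is tolerated because step 7 equilibrates it.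

Step 7
Reactants: 14 methyl (4E)-5-methoxy-9-(4-methoxyphenyl)-4-methyl-3,7-dioxonon-4-enoate
Product: 16 1-(4,6-dihydroxy-2-methoxy-3-methylphenyl)-3-(4-methoxyphenyl)propan-1-one, via cyclohexenedione 15 (not isolated)
Conditions: Mg(OMe)2 (4 equiv), MeOH, rt to reflux; then cold 1 M HCl
Reagents that add atoms: none
Why: Mg(OMe)2 first turns the β-keto ester end of 14 into its magnesium chelate, and further methoxide reversibly removes a proton from C4a, which is α to the C4 ketone and, through the C5=C6 enol ether, vinylogous to the C7 ketone. The C4a carbanion adds to the C8a ester carbonyl in a 6-exo-trig closure (ring C8a–C8–C7–C6–C5–C4a), methoxide leaves, and the cyclohexenedione 15 enolises at once to the arene 16, held as a magnesium phenoxide chelated to the C4 ketone. The closest known reaction is the base- or magnesium-mediated Claisen (Dieckmann-type) cyclisation of 3,5,7-triketo esters to acylphloroglucinols, here with one carbonyl carried as its methyl enol ether. No stereocentre is formed; the E enol ether places C4a and C7 cis on the C5=C6 bond as the ring requires, and a Z isomer can equilibrate through the extended enolate or by addition–elimination of methoxide at C5. The selectivity needed is Claisen folding over aldol folding (C8 onto the C4 ketone): the magnesium chelate makes the C8 carbanion a poor nucleophile, the aldol addition is reversible and dehydrates only slowly without acid, and the Claisen path is made irreversible by loss of methoxide and aromatisation. Closure through oxygen to a 2-pyranone is excluded because the C5 oxygen is methylated, and the absence of acid keeps the enol ether from hydrolysing to a triketone. Because the C5 oxygen enters as a methyl ether, 16 carries C5–OMe, C7–OH and C8a–OH already differentiated.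

Step 8
Reactants: 16 1-(4,6-dihydroxy-2-methoxy-3-methylphenyl)-3-(4-methoxyphenyl)propan-1-one
Product: 18 7-hydroxy-5-methoxy-3-[(4-methoxyphenyl)methyl]-6-methyl-4H-chromen-4-one, via enaminone 17 (not isolated)
Conditions: BF3·OEt2, DMF, 10 to 50 °C; then MsCl, DMF, 50 to 90 °C; aq NaOAc
Reagents that add atoms: N,N-dimethylformamide, CN(C)C=O
Why: One-carbon insertion of the deoxybenzoin-to-isoflavone type applied to a dihydrochalcone: BF3 coordinates the chelated hydroxy ketone and makes the α-methylene nucleophilic, and the iminium reagent formed from DMF and MsCl formylates C3 to the enaminone 17. The C8a hydroxyl, the only one ortho to the ketone, then adds to the iminium carbon (C2) and dimethylamine is lost; free phenols such as the one at C7 are tolerated under these base-free conditions, as in the standard preparation of 7-hydroxy- and 5,7-dihydroxy-isoflavones and 3-benzylchromones.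

Step 9
Reactants: 18 7-hydroxy-5-methoxy-3-[(4-methoxyphenyl)methyl]-6-methyl-4H-chromen-4-one
Product: 20 7-hydroxy-5-methoxy-3-[(4-methoxyphenyl)methyl]-6-methyl-4-oxo-4H-chromene-8-carbaldehyde, via aldimine 19 (not isolated)
Conditions: HMTA (4 equiv), AcOH, 100 °C; then 3 M aq HCl, 80 °C
Reagents that add atoms: hexamethylenetetramine, C1N2CN3CN1CN(C2)C3; water, O
Why: Duff reaction: the iminium ion from protonated HMTA attacks C8, the only free position of ring A and ortho to the C7 hydroxyl; an internal hydride transfer gives the aldimine 19 (drawn in its simplest N–H form), which aqueous acid hydrolyses to the aldehyde. In acetic acid only a free phenol ring is reactive enough, which should keep ring B and the pyranone out; the method is established for 8-formylation of 7-hydroxy-chromones, -isoflavones and -coumarins.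

## Compound list

1 | methyl 2-methyl-3-oxobutanoate (methyl 2-methylacetoacetate; racemic, labile stereocentre) | COC(=O)C(C)C(C)=O | starting material
2 | methyl 3,3-dimethoxy-2-methylbutanoate (racemic) | COC(=O)C(C)C(C)(OC)OC | intermediate (not isolated)
3 | methyl (2E)-3-methoxy-2-methylbut-2-enoate | COC(=O)/C(C)=C(/OC)C | intermediate
4 | (2E)-3-methoxy-2-methylbut-2-enoic acid | OC(=O)/C(C)=C(/OC)C | intermediate
5 | 2,2-dimethyl-1,3-dioxane-4,6-dione (Meldrum's acid) | CC1(C)OC(=O)CC(=O)O1 | starting material
6 | (2E)-3-methoxy-2-methylbut-2-enoyl chloride | ClC(=O)/C(C)=C(/OC)C | intermediate (not isolated)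
7 | 5-[(2E)-1-hydroxy-3-methoxy-2-methylbut-2-en-1-ylidene]-2,2-dimethyl-1,3-dioxane-4,6-dione | CC1(C)OC(=O)C(=C(O)/C(C)=C(/OC)C)C(=O)O1 | intermediate
8 | (4E)-5-methoxy-4-methylhexa-1,4-diene-1,3-dione (acylketene) | O=C=CC(=O)/C(C)=C(/OC)C | intermediate (not isolated)
9 | methyl (4E)-5-methoxy-4-methyl-3-oxohex-4-enoate | COC(=O)CC(=O)/C(C)=C(/OC)C | intermediate
10 | 3-(4-methoxyphenyl)propanoic acid | COc1ccc(CCC(=O)O)cc1 | starting material
11 | 1-(1H-imidazol-1-yl)-3-(4-methoxyphenyl)propan-1-one | COc1ccc(CCC(=O)n2ccnc2)cc1 | intermediate (not isolated)
12 | N-methoxy-3-(4-methoxyphenyl)-N-methylpropanamide | COc1ccc(CCC(=O)N(C)OC)cc1 | intermediate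
13 | dilithium 1,5-dimethoxy-4-methylhexa-1,3,5-triene-1,3-diolate (dianion of 9; enolate geometries not defined) | [Li+].[Li+].COC([O-])=CC([O-])=C(C)C(=C)OC | intermediate (not isolated)
14 | methyl (4E)-5-methoxy-9-(4-methoxyphenyl)-4-methyl-3,7-dioxonon-4-enoate | COC(=O)CC(=O)/C(C)=C(/OC)CC(=O)CCc1ccc(OC)cc1 | intermediate
15 | 5-methoxy-6-[3-(4-methoxyphenyl)propanoyl]-4-methylcyclohex-4-ene-1,3-dione (racemic) | COc1ccc(CCC(=O)C2C(=O)CC(=O)C(C)=C2OC)cc1 | intermediate (not isolated)
16 | 1-(4,6-dihydroxy-2-methoxy-3-methylphenyl)-3-(4-methoxyphenyl)propan-1-one | COc1ccc(CCC(=O)c2c(O)cc(O)c(C)c2OC)cc1 | intermediate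
17 | 1-(4,6-dihydroxy-2-methoxy-3-methylphenyl)-3-(dimethylamino)-2-[(4-methoxyphenyl)methyl]prop-2-en-1-one (C=C geometry not defined) | COc1ccc(CC(=CN(C)C)C(=O)c2c(O)cc(O)c(C)c2OC)cc1 | intermediate (not isolated)
18 | 7-hydroxy-5-methoxy-3-[(4-methoxyphenyl)methyl]-6-methyl-4H-chromen-4-one | COc1ccc(Cc2coc3cc(O)c(C)c(OC)c3c2=O)cc1 | intermediate
19 | 7-hydroxy-8-(iminomethyl)-5-methoxy-3-[(4-methoxyphenyl)methyl]-6-methyl-4H-chromen-4-one | COc1ccc(Cc2coc3c(C=N)c(O)c(C)c(OC)c3c2=O)cc1 | intermediate (not isolated)
20 | 7-hydroxy-5-methoxy-3-[(4-methoxyphenyl)methyl]-6-methyl-4-oxo-4H-chromene-8-carbaldehyde | COc1ccc(Cc2coc3c(C=O)c(O)c(C)c(OC)c3c2=O)cc1 | target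

## Step count and least certain steps

Total: 9 steps. Longest linear sequence: 8 steps (steps 1, 2, 3, 4, 6, 7, 8, 9); step 5 is a one-step side branch.

**Step 7 (key step).**
- Risk: the chain may fold in the aldol mode (C8 carbanion onto the C4 ketone, followed by dehydration), or not close at all, because the C8a ester is deactivated as part of the chelated enolate. Premature hydrolysis of the enol ether would also scramble the oxygen pattern.
- Fallback: it changes the acyl acceptor to a thioester and the closure to aprotic, non-chelating conditions. It sets out from 7 and 12 and returns at 16. Heating 7 with 2-methylpropane-2-thiol in toluene should give S-tert-butyl (4E)-5-methoxy-4-methyl-3-oxohex-4-enethioate F1. Its dianion (LiN(iPr)2, 2.2 equiv, THF) is acylated with 12 to S-tert-butyl (4E)-5-methoxy-9-(4-methoxyphenyl)-4-methyl-3,7-dioxonon-4-enethioate F2. F2 is then closed with Cs2CO3 in MeCN; the more electrophilic thioester carbon and the better leaving group should favour attack of C4a at C8a, giving 16 with loss of the thiol.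

**Step 6.**
- Risk: the second deprotonation may be incomplete, protons may be transferred between the dianion and the α-methylene of 12, or the internal carbanion carbon C8 may be acylated. The bis-enolate may also react sluggishly at the temperatures it tolerates.
- Fallback: it replaces the dianion by the monoanion of a dioxinone-masked keto ester. It sets out from 7 and 12 and returns at 14. Heating 7 in toluene with acetone should give 6-[(2E)-3-methoxybut-2-en-2-yl]-2,2-dimethyl-4H-1,3-dioxin-4-one F3, which has no acidic C8 hydrogens. One equivalent of LiN(iPr)2 deprotonates its terminal methyl, and acylation with 12 gives 6-[(2E)-3-methoxy-7-(4-methoxyphenyl)-5-oxohept-2-en-2-yl]-2,2-dimethyl-4H-1,3-dioxin-4-one F4. Heating F4 in toluene/MeOH releases acetone, and methanol traps the acylketene as 14.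

**Step 8.**
- Risk: the iminium/sulfonyl chloride mixture may formylate C8 of ring A or sulfonylate the free C7 phenol, and BF3 may assist loss of the peri C5 methyl group on heating.
- Fallback: a base-mediated Claisen formylation followed by acid dehydration, setting out from 16 and returning at 18. Treatment of 16 with excess NaH and ethyl formate in THF formylates the α-methylene, and the product closes onto C8a–OH as the hemiacetal 2,7-dihydroxy-5-methoxy-3-[(4-methoxyphenyl)methyl]-6-methyl-2,3-dihydro-4H-chromen-4-one F5. Warming F5 in AcOH with cat. H2SO4 dehydrates it to 18.

**Step 9.**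
- Risk: substitution may occur on ring B ortho to its methoxy group, or conversion may be low, because C8 is flanked by O1 and the C7 hydroxyl on a ring deactivated by the pyranone carbonyl. Amine by-products may also add to C2 and open ring C.
- Fallback: halogenation followed by carbonylative formylation, setting out from 18 and returning at 20. N-Iodosuccinimide in DMF should iodinate C8, ortho to the phenol, to give 7-hydroxy-8-iodo-5-methoxy-3-[(4-methoxyphenyl)methyl]-6-methyl-4H-chromen-4-one F6. Palladium-catalysed reductive carbonylation of F6 (Pd(OAc)2, 1,3-bis(diphenylphosphino)propane, CO, Et3SiH, Na2CO3, DMF) then gives 20.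

## Further compounds

F1 | step 7 | S-tert-butyl (4E)-5-methoxy-4-methyl-3-oxohex-4-enethioate | CC(C)(C)SC(=O)CC(=O)/C(C)=C(/OC)C
F2 | step 7 | S-tert-butyl (4E)-5-methoxy-9-(4-methoxyphenyl)-4-methyl-3,7-dioxonon-4-enethioate | CC(C)(C)SC(=O)CC(=O)/C(C)=C(/OC)CC(=O)CCc1ccc(OC)cc1
F3 | step 6 | 6-[(2E)-3-methoxybut-2-en-2-yl]-2,2-dimethyl-4H-1,3-dioxin-4-one | CC1(C)OC(=O)C=C(O1)/C(C)=C(/OC)C
F4 | step 6 | 6-[(2E)-3-methoxy-7-(4-methoxyphenyl)-5-oxohept-2-en-2-yl]-2,2-dimethyl-4H-1,3-dioxin-4-one | CC1(C)OC(=O)C=C(O1)/C(C)=C(/OC)CC(=O)CCc1ccc(OC)cc1
F5 | step 8 | 2,7-dihydroxy-5-methoxy-3-[(4-methoxyphenyl)methyl]-6-methyl-2,3-dihydro-4H-chromen-4-one (racemic mixture of diastereomers) | COc1ccc(CC2C(O)Oc3cc(O)c(C)c(OC)c3C2=O)cc1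
F6 | step 9 | 7-hydroxy-8-iodo-5-methoxy-3-[(4-methoxyphenyl)methyl]-6-methyl-4H-chromen-4-one | COc1ccc(Cc2coc3c(I)c(O)c(C)c(OC)c3c2=O)cc1
A1 | alternative 1 | 7-hydroxy-5-methoxy-3-(4-methoxybenzyl)-6-methyl-4H-chromen-4-one (identical with 18) | COc1ccc(Cc2coc3cc(O)c(C)c(OC)c3c2=O)cc1
A2 | alternative 1 | 3-(4-methoxybenzyl)-5-(4-tolylsulfinyl)-4H-pyran-4-one (racemic at sulfur) | COc1ccc(Cc2cocc(S(=O)c3ccc(C)cc3)c2=O)cc1
A3 | alternative 1 | 1,1-dimethoxy-2-methyl-3-(trimethylsilyloxy)buta-1,3-diene | COC(OC)=C(C)C(=C)O[Si](C)(C)C
A4 | alternative 2 | 3-bromo-5-methoxy-7-(methoxymethoxy)-6-methyl-4H-chromen-4-one | COCOc1cc2occ(Br)c(=O)c2c(OC)c1C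
A5 | alternative 2 | tert-butyl{[4-methoxy-6-(methoxymethoxy)-5-methyl-1-benzofuran-3-yl]oxy}dimethylsilane | COCOc1cc2occ(O[Si](C)(C)C(C)(C)C)c2c(OC)c1C
A6 | alternative 3 | (E)-5-methoxy-3-(4-methoxybenzylidene)-6-methyl-7-(triisopropylsiloxy)chroman-4-one | COc1ccc(/C=C2/C(=O)c3c(OC)c(C)c(O[Si](C(C)C)(C(C)C)C(C)C)cc3OC2)cc1
A7 | alternative 3 | 2-methoxy-6-{[3-(4-methoxyphenyl)prop-2-yn-1-yl]oxy}-3-methyl-4-(triisopropylsilyloxy)benzaldehyde | COc1ccc(C#CCOc2cc(O[Si](C(C)C)(C(C)C)C(C)C)c(C)c(OC)c2C=O)cc1
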